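## Analysis of the target

The target 16 is a benzene ring with four substituents in a 1,2,4,5-arrangement. C1 carries the aryl ester oxygen of a tiglate, C2 a 2,2-disubstituted oxirane bound through its quaternary carbon, C4 a methoxy group and C5 a methyl group. The only stereocentre is the quaternary oxirane carbon (R). It bears the aryl ring, the oxirane oxygen, the oxirane CH2 and a CH2O-isovaleryl arm, and no second stereocentre can relay information to it. The E double bond of the tiglate is the only other stereo-element and comes in with the acyl group.

Three groups are fragile. The 2-aryl oxirane is a tertiary benzylic ether on an electron-rich ring and opens under acid. The aryl tiglate is an activated ester that is cleaved by nucleophiles and can lose its conjugation. A free phenol on C1 would attack the oxirane CH2 and close a 2,3-dihydrobenzofuran.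

The centre is chiral only because its two oxygenated one-carbon arms differ. Any acyl shift from one arm to the other therefore erases the configuration. The difficulty is to build this fully substituted carbon enantioselectively while the two arms stay distinguishable.

The strategy rests on the ortho relationship of the oxygen on C1 and the quaternary carbon on C2. That oxygen, C1, C2, the quaternary carbon and one arm raised to the carboxyl level make up the five-membered lactone of a benzofuran-2(3H)-one. The quaternary carbon is C3 of this lactone, alpha to the carbonyl, and is reached from a flat enolate.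

## Retrosynthetic reasoning

**Oxirane O–CH2 bond (16 to 14).** The oxirane is the most fragile group and is made last. It is opened at its O–CH2 bond, not at the quaternary carbon, so the stereocentre is never part of a substitution. The precursor is mesylate 14, whose tertiary oxygen is a triethylsilyl ether. Forward, fluoride frees the alkoxide 15, which displaces the neighbouring mesylate at once. The medium stays close to neutral and the phenol is already esterified.

**Mesylate S–O and aryl ester C–O bonds (14 to 13 to 11 and 12).** The mesyl group goes back to primary alcohol 13, and the tiglate goes back to phenol 11 and tigloyl chloride 12. The order is fixed: the phenol must be acylated before a leaving group exists on the arm, otherwise the phenoxide would displace it in a five-membered ring closure. The forward acylation has to pick the phenol in the presence of a hindered primary alcohol.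

**Reconnection to the lactone (11 to 9).** The phenol oxygen and the CH2OH arm of 11 are tied together as the aryl lactone 9, so the arm sits at the carboxyl oxidation level. One reduction then frees both the phenol and the primary alcohol, through aldehyde 10. Up to this point the two arms differ in oxidation level and cannot be exchanged. The forward step must reduce an aryl ester beside an alkyl ester.

**Isovalerate C–O bond (9 to 7 and 8).** The ester on the second arm is cut to alcohol 7 and isovaleryl chloride 8. Alcohol 7 is a beta-hydroxy lactone that can lose formaldehyde by retro-aldol, so it is acylated directly. The isovalerate is both the block against retro-aldol and the ester of the target, which saves a protecting group.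

**C3–CH2OH bond (7 to 5 and 6).** This is the disconnection that carries the plan. Cutting it leaves the 3-silyloxy lactone 5 and formaldehyde 6. The forward reaction is an enantioselective addition of the enolate of 5 to 6 under a chiral Lewis acid of trivalent scandium. It forms the quaternary stereocentre in a C–C bond formation on a rigid bicyclic enolate, with the smallest possible electrophile.

**Silyl ether, lactone and aryl–C bond (5 to 4 to 3 to 1 and 2).** The silyl ether comes from hydroxy lactone 4, which is the lactone of mandelic acid 3. Acid 3 is cut at the bond between the ring and the carbinol carbon, giving phenol 1 and glyoxylic acid 2. A triethylsilyl ether is chosen over a tert-butyldimethylsilyl ether. At this congested tertiary position the bulkier group would need forcing fluoride conditions at the end, and the aryl tiglate would not survive them.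

## Alternatives that were turned down

**Alternative 1: benzannulation of a chromium carbene with an enantiopure alkynyl oxirane.**
- Disconnection: the benzene ring itself, at three ring bonds: C(OMe)–CH, C(oxirane-bearing)–C(OH) and C(OH)–CH.
- Forward key step: the terminal alkyne [(2R)-2-ethynyloxiran-2-yl]methyl 3-methylbutanoate A1 and the carbene complex (CO)5Cr=C(OMe)C(Me)=CH2 A2 combine by alkyne insertion, CO insertion and electrocyclisation (Dötz benzannulation). The product is the phenol [(2R)-2-(2-hydroxy-5-methoxy-4-methylphenyl)oxiran-2-yl]methyl 3-methylbutanoate A3.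
- For: the whole substitution pattern is assembled in one step, with regiochemistry set by the terminal alkyne. The stereocentre sits in the small fragment A1, and only the tigloylation follows. On convergence and on the length of the endgame this plan is stronger, and it has no arm-exchange problem after the ring is made.
- Against: A3 is exactly the free phenol next to the oxirane that closes to a dihydrobenzofuran, and it forms in a warm mixture containing zerovalent chromium. Release of the arene from its Cr(CO)3 complex needs an oxidant, which also attacks the hydroquinone monoether. A propargylic oxirane can ionise at a low-valent metal. A1 needs its own enantioselective synthesis of a quaternary ethynyl oxirane, so the total step count is not lower, and chromium is used stoichiometrically.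
- Comparison: the chosen route is linear and longer after the stereocentre is set, but the phenol is never free while the oxirane exists.

**Alternative 2: asymmetric Corey–Chaykovsky methylene transfer to an aryl ketone.**
- Disconnection: both bonds of the oxirane CH2, back to the ketone 2-[2-(tert-butyldimethylsilyloxy)-5-methoxy-4-methylphenyl]-2-oxoethyl 3-methylbutanoate A4.
- Forward key step: dimethylsulfoxonium methylide A5 adds to A4 under LaLi3(binaphthoxide)3 with a triarylphosphine oxide. The product is [(2R)-2-[2-(tert-butyldimethylsilyloxy)-5-methoxy-4-methylphenyl]oxiran-2-yl]methyl 3-methylbutanoate A6.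
- For: the stereocentre and the oxirane are made together in one step from a ketone that is a few steps from the phenol. On step count this plan is clearly stronger.
- Against: this catalyst type distinguishes a methyl group from a larger group. Here the two groups are an ortho-substituted aryl ring and a CH2O-acyl group. The CH2 of A4 is acidic and the ylide is a base, and the ylide can also take the acyl group of the ester. After the key step the silyl group on the phenol must be exchanged for the tiglate, which passes through a phenoxide next to the oxirane.
- Comparison: the chosen route is longer, but its stereo-determining step uses a flat lactone enolate with one enolisable position and formaldehyde, a pairing close to known cases, and the phenol is esterified before the oxirane is formed.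

**Alternative 3: desymmetrising isovalerylation of a prochiral 2-arylglycerol.**
- Disconnection: the ester C(=O)–O bond of the isovalerate, back to the triol 4-methoxy-5-methyl-2-(1,2,3-trihydroxypropan-2-yl)phenyl (2E)-2-methylbut-2-enoate A7.
- Forward key step: isovaleryl chloride 8 acylates one enantiotopic CH2OH of A7 under Cu(OTf)2 (divalent copper) with a chiral phenyl-bisoxazoline ligand. The product is 2-[(2R)-1,2-dihydroxy-3-(3-methylbutanoyloxy)propan-2-yl]-4-methoxy-5-methylphenyl (2E)-2-methylbut-2-enoate A8.
- For: all chemistry before the key step is achiral, the stereocentre is set two steps from the target, and the acyl group introduced is the one needed. 2-Substituted glycerols are the substrate class for which this type of acylation is known. On step economy and closeness of precedent this plan is as strong or stronger.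
- Against: the known cases use aroyl chlorides, and an aliphatic acyl chloride is less discriminating. A7 carries an activated aryl ester a few atoms from three hydroxyl groups, so the tigloyl group can move to a copper alkoxide. A8 has a free tertiary hydroxyl between the arms, and two successive 1,2-acyl shifts through five-membered intermediates exchange the arms and erase the configuration.
- Comparison: the chosen route also passes through a 1,3-hydroxy ester (11 and 13). There, however, the tertiary oxygen stays silylated until the last step, so only the slower direct 1,3-shift remains, and the stereocentre is built by C–C bond formation while the arms differ in oxidation level.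

Key step: step 4

Remark: the sense of induction of the N,N'-dioxide ligand on this enolate cannot be derived from the structure alone. It is assumed that one antipode of the ligand (made from (S)- or (R)-pipecolic acid) delivers the (S)-lactone 7, and that antipode is used.

## Route

**Step 1**
Reactants: 1 4-methoxy-3-methylphenol; 2 glyoxylic acid
Product: 3 rac-2-hydroxy-2-(2-hydroxy-5-methoxy-4-methylphenyl)acetic acid
Conditions: 2 (50% aq., 1.2 equiv), NaOH (2.5 equiv), H2O, N2, 25 °C; then HCl to pH 1
Reagents that add atoms: none
Why: Hydroxyalkylation of a phenolate by glyoxylate (electrophilic aromatic substitution, the mandelic acid condensation). The para position is blocked by the methoxy group, and of the two ortho positions the open one para to the methyl group should react in preference to the one wedged between O and CH3.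

**Step 2**
Reactants: 3 rac-2-hydroxy-2-(2-hydroxy-5-methoxy-4-methylphenyl)acetic acid
Product: 4 rac-3-hydroxy-5-methoxy-6-methyl-1-benzofuran-2(3H)-one
Conditions: p-TsOH·H2O (5 mol %), toluene, reflux, Dean–Stark
Reagents that add atoms: none
Why: Acid-catalysed lactonisation (intramolecular Fischer esterification) of an ortho-hydroxyaryl acetic acid to a five-membered aryl lactone, driven by azeotropic removal of water.

**Step 3**
Reactants: 4 rac-3-hydroxy-5-methoxy-6-methyl-1-benzofuran-2(3H)-one
Product: 5 rac-5-methoxy-6-methyl-3-(triethylsilyloxy)-1-benzofuran-2(3H)-one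
Conditions: TESCl, imidazole, CH2Cl2, 0 °C to rt, Ar
Reagents that add atoms: chlorotriethylsilane (TESCl), CC[Si](Cl)(CC)CC
Why: Imidazole-mediated silylation of a secondary alcohol. The triethylsilyl ether should survive steps 4 to 8 and still be cleaved by fluoride at low temperature in step 9.

**Step 4**
Reactants: 5 rac-5-methoxy-6-methyl-3-(triethylsilyloxy)-1-benzofuran-2(3H)-one; 6 formaldehyde
Product: 7 (3S)-3-(hydroxymethyl)-5-methoxy-6-methyl-3-(triethylsilyloxy)-1-benzofuran-2(3H)-one
Conditions: Sc(OTf)3 (10 mol %), chiral N,N'-dioxide ligand (11 mol %, antipode chosen to give 7; two pipecolic acid 2,6-diisopropylanilide units joined at nitrogen by a propane-1,3-diyl chain, both nitrogens as N-oxides), 6 (3 equiv, THF solution from cracked paraformaldehyde), CH2Cl2, −20 °C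
Reagents that add atoms: none
Why: Sc(OTf)3 held by the four oxygens of the ligand keeps two neighbouring sites free; the lactone carbonyl of 5 binds there, the C3–H becomes acidic, and soft enolisation gives the scandium-bound 2-oxidobenzofuran enolate, a flat aromatic system in which the stereocentre of racemic 5 is erased. Formaldehyde, bound at the second site or hydrogen-bonded to an amide N–H of the ligand, is attacked by C3, which forms the C3–CH2 bond, and protonation releases 7 and the catalyst. The closest known reaction type is the hydroxymethylation of 3-substituted oxindoles with formaldehyde and the related enantioselective additions of 3-substituted benzofuran-2(3H)-ones under N,N'-dioxide complexes of Sc(OTf)3; the 3-silyloxy group is a new substituent on that substrate class. No ring is closed, since the lactone ring is already present. The one new stereocentre, C3 (S), is controlled by the catalyst alone: an anilide arm of the ligand screens one face of the bound enolate. The step needs facial selectivity, attack through carbon and a single addition; C3 is the only enolisable position, formaldehyde cannot enolise, O-bound hemiacetals revert, and 7 has no alpha hydrogen, so it can neither react again nor racemise by enolisation. The large difference between the flat benzo ring and the bulky OSiEt3 group on C3 gives the ligand two clearly different flanks to distinguish. Water-free formaldehyde and low temperature should protect the silyl ether from Lewis acid hydrolysis and hold back retro-aldol, and crude 7 is acylated at once in step 5.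

**Step 5**
Reactants: 7 (3S)-3-(hydroxymethyl)-5-methoxy-6-methyl-3-(triethylsilyloxy)-1-benzofuran-2(3H)-one; 8 3-methylbutanoyl chloride
Product: 9 [(3S)-5-methoxy-6-methyl-2-oxo-3-(triethylsilyloxy)-2,3-dihydro-1-benzofuran-3-yl]methyl 3-methylbutanoate
Conditions: 8, pyridine, DMAP (5 mol %), CH2Cl2, −20 to 0 °C
Reagents that add atoms: none
Why: Pyridine/DMAP acylation of a neopentyl-type primary alcohol; no alkoxide is formed, so retro-aldol should not start, and after esterification it is no longer possible.

**Step 6**
Reactants: 9 [(3S)-5-methoxy-6-methyl-2-oxo-3-(triethylsilyloxy)-2,3-dihydro-1-benzofuran-3-yl]methyl 3-methylbutanoate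
Product: 11 (2R)-3-hydroxy-2-(2-hydroxy-5-methoxy-4-methylphenyl)-2-(triethylsilyloxy)propyl 3-methylbutanoate, via hydroxy aldehyde 10 (not isolated)
Conditions: NaBH4, THF–EtOH (4:1), −20 to 0 °C; quench with AcOH/pH 7 phosphate buffer at −20 °C
Reagents that add atoms: none
Why: Chemoselective borohydride reduction: the aryl lactone, with a phenoxide leaving group and an alpha oxygen, is far more electrophilic than the alkyl isovalerate, opens to aldehyde 10 and is reduced on to the primary alcohol. The stereocentre is not touched (the descriptor changes from S to R only because the CIP priorities of the arms change), and the cold, buffered quench is meant to suppress acyl and silyl shifts in the alkoxide.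

**Step 7**
Reactants: 11 (2R)-3-hydroxy-2-(2-hydroxy-5-methoxy-4-methylphenyl)-2-(triethylsilyloxy)propyl 3-methylbutanoate; 12 (2E)-2-methylbut-2-enoyl chloride
Product: 13 2-[(2R)-1-hydroxy-3-(3-methylbutanoyloxy)-2-(triethylsilyloxy)propan-2-yl]-4-methoxy-5-methylphenyl (2E)-2-methylbut-2-enoate
Conditions: 12 (1.05 equiv), Et3N (1.1 equiv, added last and slowly), CH2Cl2, −40 to −10 °C
Reagents that add atoms: none
Why: Phenol-selective O-acylation of Schotten–Baumann type: the amine activates only the acidic phenol, while the neopentyl-type alcohol reacts slowly without an acyl-transfer catalyst. Adding the amine last lets the phenol consume it, so that it does not turn 12 into a vinylketene.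

**Step 8**
Reactants: 13 2-[(2R)-1-hydroxy-3-(3-methylbutanoyloxy)-2-(triethylsilyloxy)propan-2-yl]-4-methoxy-5-methylphenyl (2E)-2-methylbut-2-enoate
Product: 14 2-[(2S)-1-(methanesulfonyloxy)-3-(3-methylbutanoyloxy)-2-(triethylsilyloxy)propan-2-yl]-4-methoxy-5-methylphenyl (2E)-2-methylbut-2-enoate
Conditions: MsCl, Et3N, CH2Cl2, −10 °C
Reagents that add atoms: methanesulfonyl chloride, CS(=O)(=O)Cl
Why: Mesylation through the sulfene, which suits a hindered neopentyl-type alcohol. It caps the last free hydroxyl, so acyl migration between the arms is no longer possible (the descriptor becomes S by CIP priority only).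

**Step 9**
Reactants: 14 2-[(2S)-1-(methanesulfonyloxy)-3-(3-methylbutanoyloxy)-2-(triethylsilyloxy)propan-2-yl]-4-methoxy-5-methylphenyl (2E)-2-methylbut-2-enoate
Product: 16 2-[(2R)-2-{[(3-methylbutanoyl)oxy]methyl}oxiran-2-yl]-4-methoxy-5-methylphenyl (2E)-2-methylbut-2-enoate, via tetrabutylammonium alkoxide 15 (not isolated)
Conditions: TBAF (1.05 equiv, 1 M in THF), THF, −20 to 0 °C
Reagents that add atoms: none
Why: Fluoride desilylation followed by intramolecular Williamson etherification (3-exo-tet) of alkoxide 15 onto the neighbouring mesylate. The alkoxide is consumed as it forms, so the medium stays near neutral, and no bond at the stereocentre is made or broken, so the configuration is kept (R by CIP priority).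

## Compound list

1 | 4-methoxy-3-methylphenol | Cc1cc(O)ccc1OC | starting material
2 | glyoxylic acid (50% aqueous solution) | O=CC(=O)O | starting material
3 | rac-2-hydroxy-2-(2-hydroxy-5-methoxy-4-methylphenyl)acetic acid | COc1cc(C(O)C(=O)O)c(O)cc1C | intermediate
4 | rac-3-hydroxy-5-methoxy-6-methyl-1-benzofuran-2(3H)-one | COc1cc2c(cc1C)OC(=O)C2O | intermediate
5 | rac-5-methoxy-6-methyl-3-(triethylsilyloxy)-1-benzofuran-2(3H)-one | COc1cc2c(cc1C)OC(=O)C2O[Si](CC)(CC)CC | intermediate
6 | formaldehyde (from paraformaldehyde) | C=O | starting material
7 | (3S)-3-(hydroxymethyl)-5-methoxy-6-methyl-3-(triethylsilyloxy)-1-benzofuran-2(3H)-one | COc1cc2c(cc1C)OC(=O)[C@@]2(O[Si](CC)(CC)CC)CO | intermediate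
8 | 3-methylbutanoyl chloride (isovaleryl chloride) | CC(C)CC(=O)Cl | starting material
9 | [(3S)-5-methoxy-6-methyl-2-oxo-3-(triethylsilyloxy)-2,3-dihydro-1-benzofuran-3-yl]methyl 3-methylbutanoate | COc1cc2c(cc1C)OC(=O)[C@@]2(O[Si](CC)(CC)CC)COC(=O)CC(C)C | intermediate
10 | (2S)-2-(2-hydroxy-5-methoxy-4-methylphenyl)-3-oxo-2-(triethylsilyloxy)propyl 3-methylbutanoate | O=C[C@@](O[Si](CC)(CC)CC)(COC(=O)CC(C)C)c1cc(OC)c(C)cc1O | intermediate (not isolated)
11 | (2R)-3-hydroxy-2-(2-hydroxy-5-methoxy-4-methylphenyl)-2-(triethylsilyloxy)propyl 3-methylbutanoate | OC[C@@](O[Si](CC)(CC)CC)(COC(=O)CC(C)C)c1cc(OC)c(C)cc1O | intermediate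
12 | (2E)-2-methylbut-2-enoyl chloride (tigloyl chloride) | C/C=C(\C)C(=O)Cl | starting material
13 | 2-[(2R)-1-hydroxy-3-(3-methylbutanoyloxy)-2-(triethylsilyloxy)propan-2-yl]-4-methoxy-5-methylphenyl (2E)-2-methylbut-2-enoate | C/C=C(\C)C(=O)Oc1cc(C)c(OC)cc1[C@@](O[Si](CC)(CC)CC)(CO)COC(=O)CC(C)C | intermediate
14 | 2-[(2S)-1-(methanesulfonyloxy)-3-(3-methylbutanoyloxy)-2-(triethylsilyloxy)propan-2-yl]-4-methoxy-5-methylphenyl (2E)-2-methylbut-2-enoate | C/C=C(\C)C(=O)Oc1cc(C)c(OC)cc1[C@@](O[Si](CC)(CC)CC)(COS(C)(=O)=O)COC(=O)CC(C)C | intermediate
15 | tetrabutylammonium (2S)-1-(methanesulfonyloxy)-3-(3-methylbutanoyloxy)-2-{5-methoxy-4-methyl-2-[(2E)-2-methylbut-2-enoyloxy]phenyl}propan-2-olate | C/C=C(\C)C(=O)Oc1cc(C)c(OC)cc1[C@@]([O-])(COS(C)(=O)=O)COC(=O)CC(C)C.CCCC[N+](CCCC)(CCCC)CCCC | intermediate (not isolated)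
16 | 2-[(2R)-2-{[(3-methylbutanoyl)oxy]methyl}oxiran-2-yl]-4-methoxy-5-methylphenyl (2E)-2-methylbut-2-enoate | C/C=C(\C)C(=O)Oc1cc(C)c(OC)cc1[C@]1(COC(=O)CC(C)C)CO1 | target

## Step count and least certain steps

Total step count: 9. Longest linear sequence: 9 steps (1 to 16).

**Step 4 (key step).**
- What may go wrong: poor facial selectivity, because an oxygen substituent on C3 differs in size and Lewis basicity from the alkyl and aryl groups for which this catalyst type is known. Further risks are loss or O-to-O shift of the silyl group in the enolate, an uncatalysed racemic background reaction, and retro-aldol on work-up.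
- Fallback: set out from 5 and give up catalytic control. Hydroxymethylation with 6 under Sc(OTf)3 without ligand should give the racemic hydroxymethyl lactone rac-3-(hydroxymethyl)-5-methoxy-6-methyl-3-(triethylsilyloxy)-1-benzofuran-2(3H)-one F1. Acylation with 8 and pyridine as in step 5 should give the racemic isovalerate of the lactone F2. Preparative chromatography of this stable ester on a chiral stationary phase separates 9 from its (3R)-enantiomer F3, which is discarded. The route is rejoined at 9.

**Step 6.**
- What may go wrong: acyl migration from one arm to the other in the alkoxide formed on reduction, through a six-membered intermediate, which lowers the enantiomeric purity. Further risks are a 1,2-shift of the silyl group from the tertiary to the new primary oxygen, and slow reduction of the hindered lactone carbonyl with competing attack on the isovalerate.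
- Fallback: set out from 7 and keep the arm as an ether, which cannot migrate, during the reduction. 4-Methoxybenzyl 2,2,2-trichloroacetimidate with catalytic La(OTf)3 in toluene should give the 4-methoxybenzyl ether of the lactone F4. NaBH4 reduction then gives the phenol with a free primary alcohol F5, tigloylation with 12 and Et3N gives the aryl tiglate F6, and MsCl/Et3N gives the mesylate F7. DDQ in CH2Cl2/pH 7 buffer removes the benzyl ether to give the hydroxy mesylate with the silyl ether still in place F8, and acylation with 8 and pyridine gives 14. The route is rejoined at 14, at the cost of two extra steps.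

**Step 7.**
- What may go wrong: acylation of the primary alcohol beside or in place of the phenol, loss of conjugation of the tigloyl unit through a vinylketene formed from 12 and the amine, and base-induced acyl migration between the arms.
- Fallback: set out from 11 and make the phenol the only free hydroxyl. TESCl and imidazole in excess give the tris(triethylsilyl) compound F9. DBU in MeCN–H2O cleaves only the aryl silyl ether, giving the phenol with both alkyl oxygens silylated F10. Acylation with 12 in pyridine, where selectivity is no longer needed and no strong amine base is present, gives the aryl tiglate F11. PPTS in MeOH at 0 °C removes the primary silyl ether and leaves the hindered tertiary one. The route is rejoined at 13.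

**Step 9.**
- What may go wrong: attack of the freed alkoxide, or of fluoride and adventitious hydroxide, on the aryl tiglate. The phenoxide so formed would then open the oxirane. Desilylation at the hindered tertiary position may also be incomplete.
- Fallback: set out from 14 and separate deprotection from ring closure. HF·pyridine buffered with pyridine in THF at 0 °C gives the neutral tertiary alcohol with the mesylate in place F12, which is isolated. Cs2CO3 suspended in MeCN at 0 °C, an aprotic heterogeneous base without fluoride or hydroxide, then closes the oxirane. The route is rejoined at 16.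

## Further compounds

F1 | step 4 | rac-3-(hydroxymethyl)-5-methoxy-6-methyl-3-(triethylsilyloxy)-1-benzofuran-2(3H)-one | COc1cc2c(cc1C)OC(=O)C2(O[Si](CC)(CC)CC)CO
F2 | step 4 | rac-[5-methoxy-6-methyl-2-oxo-3-(triethylsilyloxy)-2,3-dihydro-1-benzofuran-3-yl]methyl 3-methylbutanoate | COc1cc2c(cc1C)OC(=O)C2(O[Si](CC)(CC)CC)COC(=O)CC(C)C
F3 | step 4 | [(3R)-5-methoxy-6-methyl-2-oxo-3-(triethylsilyloxy)-2,3-dihydro-1-benzofuran-3-yl]methyl 3-methylbutanoate | COc1cc2c(cc1C)OC(=O)[C@]2(O[Si](CC)(CC)CC)COC(=O)CC(C)C
F4 | step 6 | (3S)-5-methoxy-3-{[(4-methoxybenzyl)oxy]methyl}-6-methyl-3-(triethylsilyloxy)-1-benzofuran-2(3H)-one | COc1cc2c(cc1C)OC(=O)[C@@]2(O[Si](CC)(CC)CC)COCc1ccc(OC)cc1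
F5 | step 6 | (2R)-2-(2-hydroxy-5-methoxy-4-methylphenyl)-3-[(4-methoxybenzyl)oxy]-2-(triethylsilyloxy)propan-1-ol | OC[C@@](O[Si](CC)(CC)CC)(COCc1ccc(OC)cc1)c1cc(OC)c(C)cc1O
F6 | step 6 | 2-[(2R)-1-hydroxy-3-[(4-methoxybenzyl)oxy]-2-(triethylsilyloxy)propan-2-yl]-4-methoxy-5-methylphenyl (2E)-2-methylbut-2-enoate | C/C=C(\C)C(=O)Oc1cc(C)c(OC)cc1[C@@](O[Si](CC)(CC)CC)(CO)COCc1ccc(OC)cc1
F7 | step 6 | 2-[(2S)-1-(methanesulfonyloxy)-3-[(4-methoxybenzyl)oxy]-2-(triethylsilyloxy)propan-2-yl]-4-methoxy-5-methylphenyl (2E)-2-methylbut-2-enoate | C/C=C(\C)C(=O)Oc1cc(C)c(OC)cc1[C@@](O[Si](CC)(CC)CC)(COS(C)(=O)=O)COCc1ccc(OC)cc1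
F8 | step 6 | 2-[(2S)-1-hydroxy-3-(methanesulfonyloxy)-2-(triethylsilyloxy)propan-2-yl]-4-methoxy-5-methylphenyl (2E)-2-methylbut-2-enoate | C/C=C(\C)C(=O)Oc1cc(C)c(OC)cc1[C@@](O[Si](CC)(CC)CC)(COS(C)(=O)=O)CO
F9 | step 7 | (2S)-2-[5-methoxy-4-methyl-2-(triethylsilyloxy)phenyl]-2,3-bis(triethylsilyloxy)propyl 3-methylbutanoate | CC[Si](CC)(CC)OC[C@@](O[Si](CC)(CC)CC)(COC(=O)CC(C)C)c1cc(OC)c(C)cc1O[Si](CC)(CC)CC
F10 | step 7 | (2S)-2-(2-hydroxy-5-methoxy-4-methylphenyl)-2,3-bis(triethylsilyloxy)propyl 3-methylbutanoate | CC[Si](CC)(CC)OC[C@@](O[Si](CC)(CC)CC)(COC(=O)CC(C)C)c1cc(OC)c(C)cc1O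
F11 | step 7 | 2-[(2S)-1-(3-methylbutanoyloxy)-2,3-bis(triethylsilyloxy)propan-2-yl]-4-methoxy-5-methylphenyl (2E)-2-methylbut-2-enoate | C/C=C(\C)C(=O)Oc1cc(C)c(OC)cc1[C@@](O[Si](CC)(CC)CC)(CO[Si](CC)(CC)CC)COC(=O)CC(C)C
F12 | step 9 | 2-[(2S)-2-hydroxy-1-(methanesulfonyloxy)-3-(3-methylbutanoyloxy)propan-2-yl]-4-methoxy-5-methylphenyl (2E)-2-methylbut-2-enoate | C/C=C(\C)C(=O)Oc1cc(C)c(OC)cc1[C@@](O)(COS(C)(=O)=O)COC(=O)CC(C)C
A1 | alternative 1 | [(2R)-2-ethynyloxiran-2-yl]methyl 3-methylbutanoate | C#C[C@]1(COC(=O)CC(C)C)CO1
A2 | alternative 1 | pentacarbonyl[methoxy(prop-1-en-2-yl)methylidene]chromium, (CO)5Cr=C(OMe)C(Me)=CH2 | COC(=[Cr])C(C)=C.[C-]#[O+].[C-]#[O+].[C-]#[O+].[C-]#[O+].[C-]#[O+]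
A3 | alternative 1 | [(2R)-2-(2-hydroxy-5-methoxy-4-methylphenyl)oxiran-2-yl]methyl 3-methylbutanoate | Oc1cc(C)c(OC)cc1[C@]1(COC(=O)CC(C)C)CO1
A4 | alternative 2 | 2-[2-(tert-butyldimethylsilyloxy)-5-methoxy-4-methylphenyl]-2-oxoethyl 3-methylbutanoate | CC(C)CC(=O)OCC(=O)c1cc(OC)c(C)cc1O[Si](C)(C)C(C)(C)C
A5 | alternative 2 | dimethylsulfoxonium methylide | C[S+](C)(=O)[CH2-]
A6 | alternative 2 | [(2R)-2-[2-(tert-butyldimethylsilyloxy)-5-methoxy-4-methylphenyl]oxiran-2-yl]methyl 3-methylbutanoate | CC(C)(C)[Si](C)(C)Oc1cc(C)c(OC)cc1[C@]1(COC(=O)CC(C)C)CO1
A7 | alternative 3 | 4-methoxy-5-methyl-2-(1,2,3-trihydroxypropan-2-yl)phenyl (2E)-2-methylbut-2-enoate | C/C=C(\C)C(=O)Oc1cc(C)c(OC)cc1C(O)(CO)CO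
A8 | alternative 3 | 2-[(2R)-1,2-dihydroxy-3-(3-methylbutanoyloxy)propan-2-yl]-4-methoxy-5-methylphenyl (2E)-2-methylbut-2-enoate | C/C=C(\C)C(=O)Oc1cc(C)c(OC)cc1[C@](O)(COC(=O)CC(C)C)CO
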